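Germacrane numbering is used: cyclodecene ring C1–C10, C1=C10 alkene, C4–C5 epoxide, C6 carbinol, C7 isopropyl carbon, C8 ester carbinol. Everything rests on closing the ten-membered ring between C7 and C8. The key step exploits the cis-1,3-diol O6/O8 that flanks C7 on this ring: boron is tied to O6 in a six-membered cyclic allylboronate (ring A), oxidation unmasks the C8 aldehyde, and a boron-templated intramolecular allylboration closes the carbocycle, sets C7 and C8 from C6 and unveils the isopropenyl precursor of the isopropyl group in one operation. The precursor is an acyclic epoxy-alkenyl chain with ring A at one end and a β,γ-unsaturated aldehyde at the other.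

Key step: step 11

Remark: compounds 1, 4, 15 (as its THF solution), 16 and 26 are taken as catalogue chemicals; acyclic intermediates carry the atom labels of the ring they become (C11–C13 are the three-carbon unit on C7, C14 and C15 the methyls on C10 and C4).

Step 1
Reactants: 1 tert-butyl(but-3-yn-1-yloxy)dimethylsilane
Product: 3 tert-butyl{[(3E)-4-iodo-3-methylbut-3-en-1-yl]oxy}dimethylsilane, via alkenylalane 2 (not isolated)
Conditions: Me3Al, Cp2ZrCl2 (0.25 equiv), CH2Cl2, 0 °C to rt; then I2, THF, −30 to 0 °C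
Reagents that add atoms: trimethylaluminium C[Al](C)C; iodine II
Why: Zirconium-catalysed syn-carboalumination of the terminal alkyne (Negishi carboalumination) should place methyl on the internal carbon and aluminium cis to it on the terminal carbon, and iodinolysis with retention should give the E iodide that becomes the C1=C10 alkene.

Step 2
Reactants: 3 tert-butyl{[(3E)-4-iodo-3-methylbut-3-en-1-yl]oxy}dimethylsilane; 4 (4-bromobut-1-yn-1-yl)trimethylsilane
Product: 6 tert-butyldimethyl{[(3E)-3-methyl-8-(trimethylsilyl)oct-3-en-7-yn-1-yl]oxy}silane, via organozinc bromide 5 (not isolated)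
Conditions: 4, Zn dust, LiCl, THF, 50 °C; then 3, PdCl2(dppf) (3 mol %), THF, 40 °C
Reagents that add atoms: none
Why: Negishi sp2–sp3 cross-coupling of the alkenyl iodide with the homopropargylzinc reagent should proceed with retention of the E geometry while the capped alkyne and the silyl ether stay inert.

Step 3
Reactants: 6 tert-butyldimethyl{[(3E)-3-methyl-8-(trimethylsilyl)oct-3-en-7-yn-1-yl]oxy}silane
Product: 7 tert-butyldimethyl{[(3E)-3-methyloct-3-en-7-yn-1-yl]oxy}silane
Conditions: K2CO3, MeOH, rt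
Reagents that add atoms: none
Why: Base-catalysed methanolysis (protodesilylation) should remove only the alkynyl SiMe3 group, since the alkyl TBS ether is stable to K2CO3/MeOH.

Step 4
Reactants: 7 tert-butyldimethyl{[(3E)-3-methyloct-3-en-7-yn-1-yl]oxy}silane
Product: 10 (2E,6E)-9-[(tert-butyldimethylsilyl)oxy]-3,7-dimethylnona-2,6-dien-1-ol, via alkenylalane 8 (not isolated), via lithium alanate 9 (not isolated)
Conditions: Me3Al, Cp2ZrCl2 (0.3 equiv), CH2Cl2, rt; hexane, n-BuLi, −78 to 0 °C; (CH2O)n, THF, rt; aqueous work-up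
Reagents that add atoms: trimethylaluminium C[Al](C)C; formaldehyde (as paraformaldehyde) C=O
Why: A second Negishi carboalumination should set the E C4=C5 alkene, and hydroxymethylation of the derived alanate with formaldehyde goes with retention, the internal trisubstituted alkene being unreactive.

Step 5
Reactants: 10 (2E,6E)-9-[(tert-butyldimethylsilyl)oxy]-3,7-dimethylnona-2,6-dien-1-ol
Product: 11 [(2R,3R)-3-[(3E)-6-[(tert-butyldimethylsilyl)oxy]-4-methylhex-3-en-1-yl]-3-methyloxiran-2-yl]methanol
Conditions: Ti(OiPr)4 (10 mol %), D-(−)-diethyl tartrate (12 mol %), t-BuOOH, 4 Å molecular sieves, CH2Cl2, −20 °C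
Reagents that add atoms: tert-butyl hydroperoxide CC(C)(C)OO
Why: Sharpless asymmetric epoxidation of the primary allylic alcohol with the D-tartrate should deliver oxygen to the face that gives the (2R,3R)-epoxide (C4 and C5 of the target), as in the geraniol series, and leaves the remote alkene untouched.

Step 6
Reactants: 11 [(2R,3R)-3-[(3E)-6-[(tert-butyldimethylsilyl)oxy]-4-methylhex-3-en-1-yl]-3-methyloxiran-2-yl]methanol
Product: 12 (2S,3R)-3-[(3E)-6-[(tert-butyldimethylsilyl)oxy]-4-methylhex-3-en-1-yl]-3-methyloxirane-2-carbaldehyde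
Conditions: Dess–Martin periodinane, NaHCO3, CH2Cl2, 0 °C to rt
Reagents that add atoms: none
Why: Buffered Dess–Martin oxidation should give the α,β-epoxy aldehyde without epimerisation or epoxide opening (the descriptor at C5 changes only through CIP priorities).

Step 7
Reactants: 12 (2S,3R)-3-[(3E)-6-[(tert-butyldimethylsilyl)oxy]-4-methylhex-3-en-1-yl]-3-methyloxirane-2-carbaldehyde
Product: 13 (1R)-1-[(2R,3R)-3-[(3E)-6-[(tert-butyldimethylsilyl)oxy]-4-methylhex-3-en-1-yl]-3-methyloxiran-2-yl]prop-2-en-1-ol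
Conditions: CH2=CHMgBr, THF, −78 °C; aqueous NH4Cl
Reagents that add atoms: vinylmagnesium bromide C=C[Mg]Br
Why: Grignard addition under Felkin–Anh control (attack anti to the epoxide C–O bond, past the small hydrogen) should favour the erythro epoxy alcohol with (R) configuration at C6, the minor C6 epimer being removed by chromatography.

Step 8
Reactants: 13 (1R)-1-[(2R,3R)-3-[(3E)-6-[(tert-butyldimethylsilyl)oxy]-4-methylhex-3-en-1-yl]-3-methyloxiran-2-yl]prop-2-en-1-ol
Product: 14 (3E)-6-[(2R,3R)-3-[(1R)-1-hydroxyprop-2-en-1-yl]-2-methyloxiran-2-yl]-3-methylhex-3-en-1-ol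
Conditions: Bu4NF, THF, 0 °C to rt
Reagents that add atoms: none
Why: Fluoride-mediated silyl ether cleavage should free the C8 hydroxyl without affecting epoxide or alkenes.

Step 9
Reactants: 15 (2-methylprop-2-en-1-yl)magnesium chloride; 16 triisopropyl borate
Product: 18 diisopropyl (2-methylprop-2-en-1-yl)boronate, via borate complex 17 (not isolated)
Conditions: THF, −78 °C to rt; then HCl in Et2O, 0 °C; distillation
Reagents that add atoms: none
Why: Addition of the allyl Grignard reagent to the trialkyl borate and acidification of the borate complex is the standard synthesis of allylboronic esters.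

Step 10
Reactants: 14 (3E)-6-[(2R,3R)-3-[(1R)-1-hydroxyprop-2-en-1-yl]-2-methyloxiran-2-yl]-3-methylhex-3-en-1-ol; 18 diisopropyl (2-methylprop-2-en-1-yl)boronate
Product: 21 (6R)-6-[(2R,3R)-3-[(3E)-6-hydroxy-4-methylhex-3-en-1-yl]-3-methyloxiran-2-yl]-4-methyl-3,6-dihydro-2H-1,2-oxaborinin-2-ol (ring A hemiboronate), via bridged boronate 19 (not isolated), via bicyclic boronate 20 (not isolated)
Conditions: 18 (1.05 equiv), CH2Cl2, rt, then evaporation of i-PrOH; second-generation Grubbs catalyst RuCl2(=CHPh)(H2IMes)(PCy3) (5 mol %), CH2Cl2 (5 mM), 40 °C; then THF, pH 7 buffer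
Reagents that add atoms: water O
Why: Boronic ester annulation, in which transesterification ties the methallylboron unit to O6 (and reversibly to O8), ring-closing metathesis of the O6-bound methallyl group with the C7 vinyl group should form ring A with a necessarily Z alkene (the C1=C10 alkene cannot compete because a seven-membered ring cannot hold the trans epoxide), and hydrolysis frees the C8 alcohol while the six-membered B–O6 ester persists.

Step 11
Reactants: 21 (6R)-6-[(2R,3R)-3-[(3E)-6-hydroxy-4-methylhex-3-en-1-yl]-3-methyloxiran-2-yl]-4-methyl-3,6-dihydro-2H-1,2-oxaborinin-2-ol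
Product: 24 (1(10)E,4R,5R,6R,7R,8R)-4,5-epoxygermacra-1(10),11-diene-6,8-diol, via aldehyde 22 (not isolated), via cyclic borate 23 (not isolated)
Conditions: Dess–Martin periodinane, NaHCO3, CH2Cl2, 0 °C; filtration and dilution with toluene (2 mM), 50 °C; then MeOH, evaporation
Reagents that add atoms: none
Why: Proposed new method: the Dess–Martin oxidation frees the β,γ-unsaturated C8 aldehyde 22, whose carbonyl oxygen binds the ring boron so that C7 (γ-carbon of the B–C12–C11=C7 allyl unit) attacks C8 in an SE2′ allylboration through a bicyclo[2.2.2]-like transition state (bridges O6–C6, O8–C8 and C12–C11 between boron and C7), the B–C12 bond breaking to leave the isopropenyl group and borate 23. The closest known chemistry is the allylboration of aldehydes by six-membered cyclic allylboronic esters from boronic ester annulation, the bicyclic-transition-state allylboration of 3-borolenes and intramolecular allylborations that form five- to seven-membered rings; closure of a ten-membered ring in this way has not been shown. The ten-membered carbocycle closes by 10-exo-trig attack of C7 on the aldehyde carbon, and the 1,3,2-dioxaborinane of 23 closes at the same time by B–O8 bond formation. C7 is controlled by C6 (boron held on O6, ring-locked Z allyl geometry, attack on the face of ring A that carries the C5 tether), and C8 by the need of the aldehyde oxygen to reach that same boron, which should give O6 and O8 cis with the C7 substituent cis to both on the carbocycle, as in the target. The step needs intramolecular to beat intermolecular allyl transfer (2 mM) and needs C5 and C9 to lie anti to the C11–C12 bridge, which is secured because only this arrangement has the gauche ring torsions about C6–C7 and C7–C8 that a ten-membered ring with an E alkene and a trans epoxide can hold. Methanolysis removes boron as B(OMe)3 without acid, which the transannularly reactive epoxy-alkene would not tolerate.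

Step 12
Reactants: 24 (1(10)E,4R,5R,6R,7R,8R)-4,5-epoxygermacra-1(10),11-diene-6,8-diol
Product: 25 (1(10)E,4R,5R,6R,7R,8R)-4,5-epoxygermacr-1(10)-ene-6,8-diol
Conditions: H2 (1 atm), RhCl(PPh3)3 (10 mol %), benzene/EtOH, rt
Reagents that add atoms: none
Why: Homogeneous hydrogenation with RhCl(PPh3)3 should reduce the 1,1-disubstituted isopropenyl alkene chemoselectively and leave the trisubstituted ring alkene and the epoxide untouched.

Step 13
Reactants: 25 (1(10)E,4R,5R,6R,7R,8R)-4,5-epoxygermacr-1(10)-ene-6,8-diol; 26 4-[(tert-butyldimethylsilyl)oxy]benzoic acid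
Product: 28 (1(10)E,4R,5R,6R,7S,8R)-4,5-epoxy-6-hydroxygermacr-1(10)-en-8-yl 4-[(tert-butyldimethylsilyl)oxy]benzoate, via O-acylisourea 27 (not isolated)
Conditions: EDC·HCl, DMAP, CH2Cl2, 0 °C to rt
Reagents that add atoms: none
Why: Steglich esterification with retention at C8 should favour O8, which is flanked by the C9 methylene, over O6, which is shielded by the epoxide carbon C5 and its cis methyl C15 and is hydrogen-bonded to the epoxide.

Step 14
Reactants: 28 (1(10)E,4R,5R,6R,7S,8R)-4,5-epoxy-6-hydroxygermacr-1(10)-en-8-yl 4-[(tert-butyldimethylsilyl)oxy]benzoate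
Product: 29 (1(10)E,4R,5R,6R,7S,8R)-4,5-epoxy-6-hydroxygermacr-1(10)-en-8-yl 4-hydroxybenzoate
Conditions: Bu4NF, AcOH (1:1), THF, 0 °C
Reagents that add atoms: none
Why: Fluoride should cleave the aryl silyl ether within minutes (phenolic TBS deprotection), and acetic acid buffering avoids alkoxide formation and hence acyl migration or epoxide opening.

Compound list
1 | tert-butyl(but-3-yn-1-yloxy)dimethylsilane | C#CCCO[Si](C)(C)C(C)(C)C | starting material
2 | [(1E)-4-[(tert-butyldimethylsilyl)oxy]-2-methylbut-1-en-1-yl]dimethylalumane | C[Al](C)/C=C(\C)CCO[Si](C)(C)C(C)(C)C | intermediate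
3 | tert-butyl{[(3E)-4-iodo-3-methylbut-3-en-1-yl]oxy}dimethylsilane | I/C=C(\C)CCO[Si](C)(C)C(C)(C)C | intermediate
4 | (4-bromobut-1-yn-1-yl)trimethylsilane | C[Si](C)(C)C#CCCBr | starting material
5 | bromo[4-(trimethylsilyl)but-3-yn-1-yl]zinc | C[Si](C)(C)C#CCC[Zn]Br | intermediate
6 | tert-butyldimethyl{[(3E)-3-methyl-8-(trimethylsilyl)oct-3-en-7-yn-1-yl]oxy}silane | C[Si](C)(C)C#CCC/C=C(\C)CCO[Si](C)(C)C(C)(C)C | intermediate
7 | tert-butyldimethyl{[(3E)-3-methyloct-3-en-7-yn-1-yl]oxy}silane | C#CCC/C=C(\C)CCO[Si](C)(C)C(C)(C)C | intermediate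
8 | [(1E,5E)-8-[(tert-butyldimethylsilyl)oxy]-2,6-dimethylocta-1,5-dien-1-yl]dimethylalumane | C[Al](C)/C=C(\C)CC/C=C(\C)CCO[Si](C)(C)C(C)(C)C | intermediate
9 | lithium butyl[(1E,5E)-8-[(tert-butyldimethylsilyl)oxy]-2,6-dimethylocta-1,5-dien-1-yl]dimethylaluminate | [Li+].CCCC[Al-](C)(C)/C=C(\C)CC/C=C(\C)CCO[Si](C)(C)C(C)(C)C | intermediate
10 | (2E,6E)-9-[(tert-butyldimethylsilyl)oxy]-3,7-dimethylnona-2,6-dien-1-ol | OC/C=C(\C)CC/C=C(\C)CCO[Si](C)(C)C(C)(C)C | intermediate
11 | [(2R,3R)-3-[(3E)-6-[(tert-butyldimethylsilyl)oxy]-4-methylhex-3-en-1-yl]-3-methyloxiran-2-yl]methanol | CC(C)(C)[Si](C)(C)OCC/C(C)=C/CC[C@@]1(C)O[C@@H]1CO | intermediate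
12 | (2S,3R)-3-[(3E)-6-[(tert-butyldimethylsilyl)oxy]-4-methylhex-3-en-1-yl]-3-methyloxirane-2-carbaldehyde | CC(C)(C)[Si](C)(C)OCC/C(C)=C/CC[C@@]1(C)O[C@@H]1C=O | intermediate
13 | (1R)-1-[(2R,3R)-3-[(3E)-6-[(tert-butyldimethylsilyl)oxy]-4-methylhex-3-en-1-yl]-3-methyloxiran-2-yl]prop-2-en-1-ol | CC(C)(C)[Si](C)(C)OCC/C(C)=C/CC[C@@]1(C)O[C@@H]1[C@H](O)C=C | intermediate
14 | (3E)-6-[(2R,3R)-3-[(1R)-1-hydroxyprop-2-en-1-yl]-2-methyloxiran-2-yl]-3-methylhex-3-en-1-ol | OCC/C(C)=C/CC[C@@]1(C)O[C@@H]1[C@H](O)C=C | intermediate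
15 | (2-methylprop-2-en-1-yl)magnesium chloride | CC(=C)C[Mg]Cl | starting material
16 | triisopropyl borate | CC(C)OB(OC(C)C)OC(C)C | starting material
17 | chloromagnesium triisopropoxy(2-methylprop-2-en-1-yl)borate | CC(C)O[B-](CC(C)=C)(OC(C)C)OC(C)C.[Mg+]Cl | intermediate
18 | diisopropyl (2-methylprop-2-en-1-yl)boronate | CC(C)OB(CC(C)=C)OC(C)C | intermediate
19 | cyclic (2-methylprop-2-en-1-yl)boronate of diol 14, boron bonded to O6 and O8 (twelve-membered ring; stands for the interconverting oligomers as well) | C=C(C)CB1OCC/C(C)=C/CC[C@@]2(C)O[C@@H]2[C@@H](C=C)O1 | intermediate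
20 | ring-closed boronate: ring A (4-methyl-3,6-dihydro-2H-1,2-oxaborinine on C6) with the boron still bonded to O8 | C/C1=C\CC[C@@]2(C)O[C@@H]2[C@@H]3OB(CC(C)=C3)OCC1 | intermediate
21 | (6R)-6-[(2R,3R)-3-[(3E)-6-hydroxy-4-methylhex-3-en-1-yl]-3-methyloxiran-2-yl]-4-methyl-3,6-dihydro-2H-1,2-oxaborinin-2-ol | OCC/C(C)=C/CC[C@@]1(C)O[C@@H]1[C@@H]2OB(O)CC(C)=C2 | intermediate
22 | (3E)-6-[(2R,3R)-3-[(6R)-2-hydroxy-4-methyl-3,6-dihydro-2H-1,2-oxaborinin-6-yl]-2-methyloxiran-2-yl]-3-methylhex-3-enal | O=CC/C(C)=C/CC[C@@]1(C)O[C@@H]1[C@@H]2OB(O)CC(C)=C2 | intermediate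
23 | cyclic borate of 24 (hydroxyboranediyl bridge between O6 and O8; configuration as in 24) | C/C1=C\CC[C@@]2(C)O[C@@H]2[C@H](OB3O)[C@H](C(C)=C)[C@H](O3)C1 | intermediate
24 | (1(10)E,4R,5R,6R,7R,8R)-4,5-epoxygermacra-1(10),11-diene-6,8-diol | C/C1=C\CC[C@@]2(C)O[C@@H]2[C@H](O)[C@H](C(C)=C)[C@H](O)C1 | intermediate
25 | (1(10)E,4R,5R,6R,7R,8R)-4,5-epoxygermacr-1(10)-ene-6,8-diol | C/C1=C\CC[C@@]2(C)O[C@@H]2[C@H](O)[C@H](C(C)C)[C@H](O)C1 | intermediate
26 | 4-[(tert-butyldimethylsilyl)oxy]benzoic acid | CC(C)(C)[Si](C)(C)Oc1ccc(cc1)C(=O)O | starting material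
27 | O-acylisourea from 26 and EDC | CCN=C(NCCCN(C)C)OC(=O)c1ccc(O[Si](C)(C)C(C)(C)C)cc1 | intermediate
28 | (1(10)E,4R,5R,6R,7S,8R)-4,5-epoxy-6-hydroxygermacr-1(10)-en-8-yl 4-[(tert-butyldimethylsilyl)oxy]benzoate | C/C1=C\CC[C@@]2(C)O[C@@H]2[C@H](O)[C@H](C(C)C)[C@H](OC(=O)c2ccc(O[Si](C)(C)C(C)(C)C)cc2)C1 | intermediate
29 | (1(10)E,4R,5R,6R,7S,8R)-4,5-epoxy-6-hydroxygermacr-1(10)-en-8-yl 4-hydroxybenzoate | C/C1=C\CC[C@@]2(C)O[C@@H]2[C@H](O)[C@H](C(C)C)[C@H](OC(=O)c2ccc(O)cc2)C1 | target

Total step count: 14. Longest linear sequence: 13 steps (steps 1–8 and 10–14; step 9 makes reagent 18 on a side branch).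

Steps most likely to fail

1. Step 11 (proposed new method). The boat-like bicyclic transition state may be too slow at high dilution, so that intermolecular allyl transfer (oligomers) or migration of the C1=C10 double bond into conjugation with the aldehyde takes over. The fallback uses known chemistry, a CrCl2-mediated allyl halide–aldehyde macrocyclisation of the Nozaki–Hiyama–Kishi type, which is established for ten-membered germacrane rings; it sets out from 21 and comes back at 24. Oxidation of the C–B bond of 21 with NaBO3·4H2O in THF/H2O would give the Z allylic triol (2Z,4R)-4-[(2R,3R)-3-[(3E)-6-hydroxy-4-methylhex-3-en-1-yl]-3-methyloxiran-2-yl]-2-methylbut-2-ene-1,4-diol F1. Corey–Kim chlorination (NCS, Me2S, CH2Cl2, −20 °C) should convert only the primary allylic hydroxyl into the chloride (1R,2Z)-4-chloro-1-[(2R,3R)-3-[(3E)-6-hydroxy-4-methylhex-3-en-1-yl]-3-methyloxiran-2-yl]-3-methylbut-2-en-1-ol F2. TEMPO (cat.) with PhI(OAc)2 in CH2Cl2 should oxidise the remaining primary alcohol to the aldehyde (3E)-6-[(2R,3R)-3-[(1R,2Z)-4-chloro-1-hydroxy-3-methylbut-2-en-1-yl]-2-methyloxiran-2-yl]-3-methylhex-3-enal F3. CrCl2 in THF at high dilution would then join C7 to C8 through the allylchromium species, the O6 chromium alkoxide taking over the directing role of boron, to give 24 after aqueous work-up.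

2. Step 13. Site selectivity between the two secondary hydroxyls may be insufficient, so that O6 is acylated or both are. The fallback replaces kinetic site selection by thermodynamic acyl migration; it sets out from 25 and comes back at 28. Acylation of 25 (26, EDC·HCl, DMAP) is run to full conversion to the mixture of 28 and its regioisomer (1(10)E,4R,5R,6R,7R,8R)-4,5-epoxy-8-hydroxygermacr-1(10)-en-6-yl 4-[(tert-butyldimethylsilyl)oxy]benzoate F4. The mixture is then equilibrated with DBU in toluene; 1,3-acyl migration across the cis-1,3-diol through the six-membered orthoester anion should collect the benzoate on the less hindered O8, where the free O6–H keeps its hydrogen bond to the epoxide.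

3. Step 7. Facial selectivity of the Grignard addition to the α,β-epoxy aldehyde may be poor. The fallback sets the C6 centre by reduction instead of addition; it sets out from 12 and comes back at 13. The unseparated C6-epimer mixture from the vinyl addition to 12 is oxidised (Dess–Martin periodinane, NaHCO3) to the vinyl ketone 1-[(2S,3R)-3-[(3E)-6-[(tert-butyldimethylsilyl)oxy]-4-methylhex-3-en-1-yl]-3-methyloxiran-2-yl]prop-2-en-1-one F5. Chelation-controlled 1,2-reduction with Zn(BH4)2 in Et2O at −20 °C (zinc bridging ketone and epoxide oxygens, hydride from the open face) should then give the erythro alcohol 13.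

Further compounds
F1 | step 11 | (2Z,4R)-4-[(2R,3R)-3-[(3E)-6-hydroxy-4-methylhex-3-en-1-yl]-3-methyloxiran-2-yl]-2-methylbut-2-ene-1,4-diol | OCC/C(C)=C/CC[C@@]1(C)O[C@@H]1[C@H](O)/C=C(/C)CO
F2 | step 11 | (1R,2Z)-4-chloro-1-[(2R,3R)-3-[(3E)-6-hydroxy-4-methylhex-3-en-1-yl]-3-methyloxiran-2-yl]-3-methylbut-2-en-1-ol | OCC/C(C)=C/CC[C@@]1(C)O[C@@H]1[C@H](O)/C=C(/C)CCl
F3 | step 11 | (3E)-6-[(2R,3R)-3-[(1R,2Z)-4-chloro-1-hydroxy-3-methylbut-2-en-1-yl]-2-methyloxiran-2-yl]-3-methylhex-3-enal | O=CC/C(C)=C/CC[C@@]1(C)O[C@@H]1[C@H](O)/C=C(/C)CCl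
F4 | step 13 | (1(10)E,4R,5R,6R,7R,8R)-4,5-epoxy-8-hydroxygermacr-1(10)-en-6-yl 4-[(tert-butyldimethylsilyl)oxy]benzoate | C/C1=C\CC[C@@]2(C)O[C@@H]2[C@H](OC(=O)c2ccc(O[Si](C)(C)C(C)(C)C)cc2)[C@H](C(C)C)[C@H](O)C1
F5 | step 7 | 1-[(2S,3R)-3-[(3E)-6-[(tert-butyldimethylsilyl)oxy]-4-methylhex-3-en-1-yl]-3-methyloxiran-2-yl]prop-2-en-1-one | CC(C)(C)[Si](C)(C)OCC/C(C)=C/CC[C@@]1(C)O[C@@H]1C(=O)C=C
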